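(The earlier runs and the new flask come from a simulation with constants of no real substance, and the scatter is random.)

If a flask stops making product with substrate still in it, I freeze the substrate and read a clock off the run.

the same everywhere: E 1.1 M; J 1.1 mM

| run | Z | G | remark | time |
|---|---|---|---|---|
| birch | 2.2 M | 3 mM | the very flask that is asked about, followed so far |  |
| flask | 2.20 M | 3.0 mM |  | 2.5 d |

The flask asked about is the birch run itself, followed further, so the charges stay and the time grows from 30.0 h to 2.5 d.

birch run (percent of the E charged)

| time / h | X / % | E / % |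
|---|---|---|
| 1.50 | 3.8 | 96.0 |
| 5.00 | 11.4 | 91.2 |
| 8.00 | 12.9 | 87.1 |
| 12.0 | 16.9 | 83.8 |
| 20.0 | 20.4 | 78.5 |
| 25.0 | 20.5 | 78.1 |
| 30.0 | 20.8 | 79.3 |

(standard deviation of a reading: 1 percentage point)



* amount of X in the flask at 2.5 d, in percent of the E charged
* amount of E in the flask at 2.5 d, in percent of the E charged

In the birch run E still reads 79.3% at 30.0 h, so I treat E as nearly constant. But X gains 0.4 percentage points from 20.0 h to 30.0 h, less than the 3.8% of the first 1.50 h. So I define the stopping time τ, the last X reading divided by the first rate of making X: 8.21 h. If the rate decays exponentially on this clock, the asked time is n = 7.31 stopping times, and the X still to come is 0.014 points. I therefore commit to the last readings, within their scatter.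

The forecast says 21% X and 79% E, since, of true equilibrium and a dying catalyst, “both predict that the flask stays put”.

The flask gives 22.3% X and 77.7% E.

    Z + J ⇌ ZJ (K = 0.960 L mol⁻¹, k = 2.10 L mol⁻¹ min⁻¹)
    E + ZJ → EZJ (k = 0.960 L mol⁻¹ min⁻¹)
    EZJ → Q + D (k = 2.60 min⁻¹)
    D → J + X (k = 3.60 min⁻¹)
    J + G ⇌ JG, settled at all times (K = 170 L mol⁻¹)
    Z → Zu (k = 0.00220 min⁻¹)

In this flask the asked time of n stopping times is ten times the 0.253 d by which half of the turnover of E + ZJ into EZJ is done, and Z, the limiting reagent here although 2.20 M of it went in against 1.1 M of E, is down to 0.0089% of its charge, far less than the 78% of E. X stands at 22.0% at 1.25 d and at 22.3% at 25.0 d. In a neighbour flask with 0.0044 M of J, the same τ, if it holds there, leaves 0.04 points still to come at the asked time, and that flask holds 59.6% X with 0% of its Z left.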